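**Plan**
Numbering: ring B = C1 (bears C20H2OAc)–C2–C3–C4 (bears C11, the side-chain CHCH3)–C4a–C8a. Ring A = C4a–C5–C6 (CO2H)–C7–C8 (OH)–C8a.
Retrosynthesis: the acetate and the free acid are adjusted last. C1–C20 is cut to CO/H2 on a C1=C2 styrene, ring A is taken back to its C8 ketone, and then C2–C3 and C4–C4a are cut together.
Enabling feature: O8 sits next to C8a, so the keto form of ring A contains the enone C8(=O)–C8a=C4a. A vinyl group C1=C2 on C8a turns this into a 2-acyl-1,3-diene with termini C4a (electrophilic) and C2. The remainder, C3–C4–C11 plus the chain, is (S)-citronellal, with C3 as the CHO carbon and C4 as the enamine carbon.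
Forward: ring A is made first as a cyclohexenone ester and carried partly saturated. Ring B is closed onto it by an amine-catalysed inverse-demand [4+2] with loss of the amine. Ring A is aromatised next, and C20 is added last.
Stereochemistry: C11 comes from (S)-citronellal. C4 comes from the enamine face left open by an (R)-diarylprolinol silyl ether. C1 comes from syn addition of H and CHO to the C1=C2 face anti to the pseudoaxial C4 chain.

Key step: step 4

Assumption: ring-A centres C6 (in 1–3, 5, 8–11) and C4a (in 8–12) are carried as mixtures, because both become sp2 in step 5. The SMILES leave them open.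

Step 1
Reactants: 1 methyl cyclohex-3-ene-1-carboxylate
Product: 2 methyl 5-oxocyclohex-3-ene-1-carboxylate (racemic)
Conditions: dirhodium tetracaprolactamate Rh2(cap)4 (0.5 mol %), t-BuOOH (5 equiv), K2CO3 (0.5 equiv), CH2Cl2, rt
Reagents that add atoms: tert-butyl hydroperoxide CC(C)(C)OO
Why: This is a catalytic allylic C–H oxidation in which abstraction at the allylic CH2 remote from the ester gives an allyl radical whose two oxygenation sites lead to the same enone, while the CH2 next to the ester-bearing carbon is inductively and sterically deactivated.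

Step 2
Reactants: 2 methyl 5-oxocyclohex-3-ene-1-carboxylate
Product: 3 methyl 4-iodo-5-oxocyclohex-3-ene-1-carboxylate (racemic)
Conditions: I2 (1.5 equiv), pyridine/CH2Cl2 (1:1), 0 °C to rt
Reagents that add atoms: iodine II
Why: This α-iodination of an enone (pyridine addition, iodination, elimination, a Baylis–Hillman-type sequence) should place iodine only on the α-carbon C8a and leave the ester untouched.

Step 3
Reactants: 3 methyl 4-iodo-5-oxocyclohex-3-ene-1-carboxylate; 4 tributyl(vinyl)stannane
Product: 5 methyl 4-ethenyl-5-oxocyclohex-3-ene-1-carboxylate (racemic 2-acyl diene)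
Conditions: PdCl2(PhCN)2 (5 mol %), AsPh3 (10 mol %), CuI (10 mol %), NMP, rt; kept as a cold dilute solution and used the same day
Reagents that add atoms: none
Why: Stille coupling of an α-iodoenone with the AsPh3/CuI ligand set runs at room temperature, which matters because 2-acyl dienes such as 5 tend to dimerise on standing.

Step 4
Reactants: 5 methyl 4-ethenyl-5-oxocyclohex-3-ene-1-carboxylate; 6 (S)-citronellal
Product: 9 methyl (8R)-8-[(2S)-6-methylhept-5-en-2-yl]-4-oxo-1,2,3,4,8,8a-hexahydronaphthalene-2-carboxylate (dienone; C4 and C11 as in the target), via enamine 7 (not isolated), via aminocycloadduct 8 (not isolated)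
Conditions: 6 (1.0 equiv), (R)-2-[diphenyl(trimethylsilyloxy)methyl]pyrrolidine (20 mol %), 4-nitrobenzoic acid (20 mol %), 4 Å MS, toluene, 0 °C; slow addition of 5 (1.5 equiv), then rt
Reagents that add atoms: none
Why: Proposed new method: condensation of 6 with the amine gives the (E)-enamine 7, whose nucleophilic C4 bonds to C4a (β to C8=O, the largest LUMO coefficient of the diene C2=C1–C8a=C4a), while the developing cross-conjugated dienolate closes from its γ-carbon C2 onto the iminium carbon C3, so both bonds form in one asynchronous inverse-electron-demand Diels–Alder event to give 8, and E1cB loss of the protonated amine across C2–C3 (C2–H is vinylogously acidified by C8=O) then frees the catalyst and leaves 9. The closest known reaction types are the aminocatalytic all-carbon inverse-demand Diels–Alder reactions of aldehyde enamines with acceptor-substituted dienes that turn over by the same β-elimination, the vinylquinone Diels–Alder reaction, and the amine-catalysed Michael/aldol annulation of citronellal with methyl vinyl ketone; the new element is a 2-vinylcyclohexenone as the diene, whose readiness to dimerise argues for a sufficiently low LUMO. Ring B is the only ring closed, by intermolecular [4+2] cycloaddition (read stepwise: Michael addition, then a 6-(enolendo)-exo-trig Mannich closure). C4 is set by the catalyst, whose CPh2(OSiMe3) group blocks one face of the s-trans (E)-enamine so that the (R)-amine should give the target sense with C11 as a spectator; C3 (trans to the chain, from the E geometry) is lost on elimination, and C4a and C6 are erased in step 5, so endo/exo selectivity and the use of racemic 5 do not matter. The step needs regioselectivity (C4 to C4a, not C2), secured by the enone polarity; periselectivity over closure through O8, which is reversible under the acid co-catalyst and cannot hydrolyse over sieves; chemoselectivity, since only the aldehyde is activated and the trisubstituted side-chain alkene is inert; and a rate above diene dimerisation, helped by slow addition of 5 to preformed 7.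

Step 5
Reactants: 9 dienone from step 4
Product: 13 methyl (8S)-4-hydroxy-8-[(2S)-6-methylhept-5-en-2-yl]-7,8-dihydronaphthalene-2-carboxylate, via lithium enolate 10 (not isolated), via sulfilimine 11 (not isolated), via trienone 12 (not isolated)
Conditions: LiN(iPr)2 (1.1 equiv), THF, −78 °C; N-tert-butylbenzenesulfinimidoyl chloride (1.2 equiv), −78 °C; DBU (1.2 equiv), −78 °C to rt; aq NH4Cl
Reagents that add atoms: none
Why: This is a Mukaiyama dehydrogenation followed by base-mediated tautomerisation to the phenol, in which kinetic α′-deprotonation at C7 gives 10, sulfur attack on the reagent gives 11, syn elimination with C6–H installs C6=C7 (12), and DBU moves the C5 and C4a protons to O8 and C3, so that ring A becomes the arene, the last alkene ends conjugated at C1=C2, all C4a/C6 epimers converge on one compound, and the tertiary, hindered, only remotely activated C4–H should stay in place.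

Step 6
Reactants: 13 dihydronaphthol ester from step 5
Product: 14 methyl (5R,8S)-5-formyl-4-hydroxy-8-[(2S)-6-methylhept-5-en-2-yl]-5,6,7,8-tetrahydronaphthalene-2-carboxylate
Conditions: Rh(acac)(CO)2 (1 mol %), (R,S)-BINAPHOS (2 mol %), CO/H2 (1:1, 40 bar), toluene, 50 °C
Reagents that add atoms: carbon monoxide [C-]#[O+]
Why: In this branched-selective asymmetric hydroformylation, a reaction type established for 1,2-dihydronaphthalene, H and CHO add syn to the C1=C2 face opposite the C4 chain (pseudoaxial to avoid C5–H), the benzylic rhodium alkyl favoured by the para ester puts the formyl group on C1, (R,S)-BINAPHOS is proposed as the antipode acting in the same sense, the trisubstituted side-chain alkene is too hindered to react, and C1 should therefore emerge trans to C4 (14 may rest as its five-membered lactol with O8).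

Step 7
Reactants: 14 aldehyde from step 6
Product: 15 methyl (5R,8S)-4-hydroxy-5-(hydroxymethyl)-8-[(2S)-6-methylhept-5-en-2-yl]-5,6,7,8-tetrahydronaphthalene-2-carboxylate
Conditions: NaBH4, MeOH, 0 °C, directly on crude 14
Reagents that add atoms: none
Why: Prompt borohydride reduction of the aldehyde (or of its lactol through the open form) removes the only epimerisable position at C1 and spares the aromatic ester and the alkene.

Step 8
Reactants: 15 diol ester from step 7
Product: 16 (5R,8S)-4-hydroxy-5-(hydroxymethyl)-8-[(2S)-6-methylhept-5-en-2-yl]-5,6,7,8-tetrahydronaphthalene-2-carboxylic acid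
Conditions: LiOH·H2O (4 equiv), THF/MeOH/H2O, 45 °C; cold 1 M HCl to pH 3
Reagents that add atoms: lithium hydroxide [Li+].[OH-]
Why: Saponification of the methyl benzoate is carried out before the acetate exists, so no ester differentiation is needed and no stereocentre is base-labile at this stage.

Step 9
Reactants: 16 diol acid from step 8
Product: 17 (5R,8S)-5-(acetoxymethyl)-4-hydroxy-8-[(2S)-6-methylhept-5-en-2-yl]-5,6,7,8-tetrahydronaphthalene-2-carboxylic acid (target)
Conditions: Novozym 435 (immobilised Candida antarctica lipase B), vinyl acetate (5 equiv), MTBE, 35 °C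
Reagents that add atoms: vinyl acetate C=COC(C)=O
Why: Lipase-catalysed irreversible transesterification acetylates primary aliphatic alcohols and leaves phenols and carboxylic acids free, as known for hydroxyalkylphenols.

**Compound list**
1 | methyl cyclohex-3-ene-1-carboxylate | COC(=O)C1CCC=CC1 | starting material
2 | methyl 5-oxocyclohex-3-ene-1-carboxylate | COC(=O)C1CC=CC(=O)C1 | intermediate
3 | methyl 4-iodo-5-oxocyclohex-3-ene-1-carboxylate | COC(=O)C1CC=C(I)C(=O)C1 | intermediate
4 | tributyl(vinyl)stannane | C=C[Sn](CCCC)(CCCC)CCCC | starting material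
5 | methyl 4-ethenyl-5-oxocyclohex-3-ene-1-carboxylate | COC(=O)C1CC=C(C=C)C(=O)C1 | intermediate
6 | (S)-citronellal, (3S)-3,7-dimethyloct-6-enal | O=CC[C@@H](C)CCC=C(C)C | starting material
7 | (E)-enamine of 6 with (R)-2-[diphenyl(trimethylsilyloxy)methyl]pyrrolidine | C[Si](C)(C)OC(c1ccccc1)(c1ccccc1)[C@H]1CCCN1/C=C/[C@@H](C)CCC=C(C)C | intermediate
8 | aminocycloadduct: the 4-oxo-1,2,3,4,6,7,8,8a-octahydronaphthalene-2-carboxylate with the (R)-pyrrolidinyl group at C7 (7S) trans to the (2S)-6-methylhept-5-en-2-yl group at C8 (8S) | COC(=O)C1CC(=O)C2=CC[C@H](N3CCC[C@@H]3C(O[Si](C)(C)C)(c4ccccc4)c5ccccc5)[C@@H]([C@@H](C)CCC=C(C)C)C2C1 | intermediate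
9 | methyl (8R)-8-[(2S)-6-methylhept-5-en-2-yl]-4-oxo-1,2,3,4,8,8a-hexahydronaphthalene-2-carboxylate | COC(=O)C1CC(=O)C2=CC=C[C@@H]([C@@H](C)CCC=C(C)C)C2C1 | intermediate
10 | lithium C7=C8 enolate of 9 | COC(=O)C1C=C(O[Li])C2=CC=C[C@@H]([C@@H](C)CCC=C(C)C)C2C1 | intermediate
11 | 9 bearing S(Ph)=N-t-Bu at C7 (naphthalene C3) | COC(=O)C1C(S(=NC(C)(C)C)c3ccccc3)C(=O)C2=CC=C[C@@H]([C@@H](C)CCC=C(C)C)C2C1 | intermediate
12 | methyl (8R)-8-[(2S)-6-methylhept-5-en-2-yl]-4-oxo-1,4,8,8a-tetrahydronaphthalene-2-carboxylate | COC(=O)C1=CC(=O)C2=CC=C[C@@H]([C@@H](C)CCC=C(C)C)C2C1 | intermediate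
13 | methyl (8S)-4-hydroxy-8-[(2S)-6-methylhept-5-en-2-yl]-7,8-dihydronaphthalene-2-carboxylate | COC(=O)c1cc(O)c2C=CC[C@@H]([C@@H](C)CCC=C(C)C)c2c1 | intermediate
14 | methyl (5R,8S)-5-formyl-4-hydroxy-8-[(2S)-6-methylhept-5-en-2-yl]-5,6,7,8-tetrahydronaphthalene-2-carboxylate | O=C[C@@H]1CC[C@@H]([C@@H](C)CCC=C(C)C)c2cc(C(=O)OC)cc(O)c21 | intermediate
15 | methyl (5R,8S)-4-hydroxy-5-(hydroxymethyl)-8-[(2S)-6-methylhept-5-en-2-yl]-5,6,7,8-tetrahydronaphthalene-2-carboxylate | OC[C@@H]1CC[C@@H]([C@@H](C)CCC=C(C)C)c2cc(C(=O)OC)cc(O)c21 | intermediate
16 | (5R,8S)-4-hydroxy-5-(hydroxymethyl)-8-[(2S)-6-methylhept-5-en-2-yl]-5,6,7,8-tetrahydronaphthalene-2-carboxylic acid | OC[C@@H]1CC[C@@H]([C@@H](C)CCC=C(C)C)c2cc(C(=O)O)cc(O)c21 | intermediate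
17 | (5R,8S)-5-(acetoxymethyl)-4-hydroxy-8-[(2S)-6-methylhept-5-en-2-yl]-5,6,7,8-tetrahydronaphthalene-2-carboxylic acid | CC(=O)OC[C@@H]1CC[C@@H]([C@@H](C)CCC=C(C)C)c2cc(C(=O)O)cc(O)c21 | target

Total step count: 9. Longest linear sequence: 9 (from 1).

**Steps most likely to fail**

Step 4. Three things may go wrong. Dimerisation of the diene may outrun the cross-cycloaddition. Closure through O8 may hold the catalyst as an aminal. Loss of the hindered amine may be too slow for turnover. The fallback sets out from 6 and 5 and returns at 9.
- 6 would be converted with TBSOTf/Et3N into the tert-butyldimethylsilyl enol ether of citronellal F1.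
- As a preformed oxygen-donor dienophile, this would be combined with 5 under Yb(fod)3 catalysis. This is a lanthanide-catalysed inverse-demand Diels–Alder reaction of an enol ether with a 2-carbonyl diene, mild enough for the side-chain alkene. It would give the 3-silyloxy cycloadduct F2.
- DBU would expel the silanol by E1cB and return 9.
- C4 would then be governed only by the endo rule and by C11, so the C4 epimers would have to be separated at 13.

Step 5. Enolisation may run along the dienone towards C4. Proton shuffling may aromatise ring B instead of ring A. The cyclohexadiene may be lost to oxidation. The fallback sets out from 9 and returns at 13, and takes ring B out of play first.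
- Diimide (2-nitrobenzenesulfonylhydrazide, Et3N) would saturate only the cis-disubstituted C2=C3 bond, giving the octahydro enone F3.
- The reagents of step 5 would then aromatise ring A to the tetralin phenol F4.
- Ag2O would oxidise the benzylic position ortho to the phenol (C1) to the ortho-quinone methide F5. C4 lies meta to the phenol and is not activated.
- F5 should tautomerise by a 1,5-hydrogen shift to the vinylphenol 13.

Step 6. The formyl group may be delivered to C2 because of the peri hydroxyl group. The alkene may migrate along ring B through reversible rhodium hydride addition. Facial discrimination may be too weak. The aldehyde may epimerise before reduction. The fallback sets out from 13 and returns at 15.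
- It is a copper hydride-catalysed reductive hydroxymethylation of the styrene with CO2. Conditions would be Cu(OAc)2, DTBM-SEGPHOS (the antipode matched to the substrate bias), (EtO)3SiH with extra silane allowed for the phenol, CO2 at 1 atm, then NH4F work-up.
- Here the regiochemistry rests on formation of the benzylic copper species at C1.
- No epimerisable aldehyde is ever present.

Further compounds
F1 | step 4 | (S)-citronellal tert-butyldimethylsilyl enol ether (E/Z) | CC(C)(C)[Si](C)(C)OC=C[C@@H](C)CCC=C(C)C
F2 | step 4 | methyl 7-(tert-butyldimethylsilyloxy)-8-[(2S)-6-methylhept-5-en-2-yl]-4-oxo-1,2,3,4,6,7,8,8a-octahydronaphthalene-2-carboxylate | COC(=O)C1CC(=O)C2=CCC(O[Si](C)(C)C(C)(C)C)C([C@@H](C)CCC=C(C)C)C2C1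
F3 | step 5 | methyl (8S)-8-[(2S)-6-methylhept-5-en-2-yl]-4-oxo-1,2,3,4,6,7,8,8a-octahydronaphthalene-2-carboxylate | COC(=O)C1CC(=O)C2=CCC[C@@H]([C@@H](C)CCC=C(C)C)C2C1
F4 | step 5 | methyl (8S)-4-hydroxy-8-[(2S)-6-methylhept-5-en-2-yl]-5,6,7,8-tetrahydronaphthalene-2-carboxylate | COC(=O)c1cc(O)c2CCC[C@@H]([C@@H](C)CCC=C(C)C)c2c1
F5 | step 5 | ortho-quinone methide of F4 (O8=C8, C8a=C1) | COC(=O)C1=CC(=O)C2=CCC[C@@H]([C@@H](C)CCC=C(C)C)C2=C1
F0 | step 6 | none | none
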